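Remark: atoms are numbered as in eremophilane throughout (ring A: C1–C5 and C10; ring B: C5–C10; C14 = methyl on C5; C15 = methyl on C4; side chain on C7: C11, ester carbon C12, methyl C13). In this numbering the target is (3S,4R,5R,10R,11R). Assumption: (R)-1-(2,4,6-triisopropylphenyl)ethanol and (R)-4-benzyl-1,3-oxazolidin-2-one are taken as commercial.

## Structural features

The target is a cis-fused decalin: ring A (C1–C5, C10) is a saturated cyclohexane and ring B (C5–C10) a cyclohex-2-en-1-one with C8=O and C6=C7. Ring A carries four contiguous stereocentres: C3 (O-angeloyl), C4 (methyl C15), the quaternary C5 (methyl C14) and the ring-fusion C10 (H). The oxygen, both methyl groups and H10 lie on one face, so C6 and C9 of ring B lie together on the other. A fifth stereocentre, C11, stands on the C7 side chain, 1,4 to C5 and too remote for relay from ring A. Fragile groups are the angelate (Z to E isomerisation), the enone, and C11–H, which is α to the ester and allylic (epimerisation, or migration of C6=C7 to C7=C11). The real difficulty is the all-cis C3/C4/C5/C10 tetrad with its quaternary centre at the ring fusion, together with a ring B in which carbonyl, double bond and branched C7 substituent sit on defined sides of C8. The key step exploits the fact that C1 and C2 are bare methylenes, C8 is a carbonyl carbon and C10 lies between them: a C1=C2 alkene and a C7=C8 enolate are exactly what a [3,3] shift leaves behind when it makes C9–C10 and breaks a bond between C2 and C7. Reconnecting C2 to C7 turns the decalin into a bicyclo[2.2.2]octene in which C3, C4 and C5 can be set together by one Diels–Alder reaction of a Z-alkene (C3=C4).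

## Logic of the disconnections

28 is cut at the acyl C–O bond on the C3 oxygen into 25 and 26. The Z-configured unsaturated ester is the group most prone to isomerise, so it is introduced last. The forward step must acylate a hindered secondary alcohol without Z to E isomerisation and without epimerising C11.

25 is traced to 24 by restoring the O–C bond to the benzylic auxiliary, which doubles as the protecting group of the C3 oxygen from the cycloaddition onwards. The cleavage must spare the enone and C11.

24 is traced to 23, then to 22. The C6=C7 double bond is removed and C8=O is masked as the C7=C8 ethyl enol ether (23); the C1=C2 double bond is then restored (22). The enol ether records on which side of C8 the unsaturation belongs, so no regiochemical choice between C7 and C9 is left. The forward dehydrogenation must take hydride from C6 and not from C9 or C11, and the hydrogenation must spare the tetrasubstituted enol ether.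

22 is traced to 21 and 21 to 19 by exchanging the methoxy group for the oxazolidinone and cutting the C11–C13 bond. C11 is too far from the ring stereocentres, so it is set by the auxiliary. The ester exchange must not epimerise C11.

19 is cut at the C7–C11 bond into 14 and 17 (through 18). This bond joins the α-carbon of the masked C8 ketone to the α-carbon of the carboxyl group, two carbons of like polarity. The union becomes possible because C7 carries a leaving group (the oxygen of the former ketone) and is the electrophile in a palladium-catalysed coupling. The demand is coupling at a tetrasubstituted, alkoxy-substituted alkenyl triflate. 17 is cut at the N-acyl bond into 15 and 16.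

14 is traced through 13 and 12 to 11 by cutting the C9–C10 bond and rejoining C2 to C7 (retro-[3,3]). The cis-decalin becomes a bridged bicycle in which C10 is no longer a stereocentre and ring B is reduced to a two-carbon appendage on C7. The forward step needs the alkenyl group on C7 syn to the C1=C10 bridge, a rearrangement faster than fragmentation of the alkoxide, and trapping of the enolate on oxygen.

11 is cut at the C7–C8 bond into 8 and 9 (through 10). The two-carbon unit brings C9 and C8 together with the oxygen that will become the C8 carbonyl. The addition must take place on the ketone face next to the C1=C10 bridge.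

8 is traced to 7 by restoring the two C6–O bonds. The ketal is needed only because the diene partner of the cycloaddition is stable solely as an o-quinone monoketal.

7 is cut at the C2–C3 and C4–C5 bonds into 6 and 4 (retro-Diels–Alder), and 6 is traced to 5 by re-aromatisation. Three ring stereocentres (C3, C4, C5) come from one event: the Z-alkene gives cis O/C15, the endo orientation puts both cis to C14, and the ether stereocentre of 4 selects the absolute sense. The cycloaddition must be regioselective (C4 to C5), endo and face-selective, and faster than dimerisation of 6.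

4 is traced to 3 (double-bond shift) and 3 is cut at the O–allyl bond into 1 and 2. C3, C4 and C15 of the target thus come from 2, and the only purchased stereocentre of the ring system is that of 1.

## Other disconnections considered

Alternative 1: the first route to come to mind cuts C5–C6 and C9=C10 (Robinson annulation). A ring-A ketone A1 with C3 and C4 in place is annulated with a vinyl ketone to give the octalone A2.
- A2 carries the enone as C9=C10–C8=O, on the wrong side of C8. C10 must then be created by a cis-selective reduction, and C6=C7 plus the C7 substituent must be introduced on a ketone that can enolise towards C7 or C9.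
- C5 is set relative to C4 by alkylating an enolate whose two faces differ only slightly.
- A1 itself needs a separate asymmetric synthesis.
- The chosen plan sets C3, C4 and C5 in one cycloaddition and leaves oxygen and unsaturation of ring B in regiodefined positions.

Alternative 2: the same [3,3] shift in the opposite sense cuts C5–C6 and rejoins C3 to C8. The ethynyl carbinol A3, on alkoxide-accelerated rearrangement, gives an allenolate and after protonation the dienol ether enone A4, with ring B complete in one step.
- C3 and C4 remain sp2 in A4 and would have to be reduced from a face chosen only by the balance between the angular methyl and ring B in a flexible cis-decalin.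
- The rearrangement would have to form the quaternary centre at a methyl-bearing alkene carbon.
- A3 has no handle for absolute configuration.
- The chosen sense keeps C3, C4 and C5 as sp3 centres fixed before the rearrangement and makes the new bond at an unsubstituted alkene carbon.

Alternative 3: cutting C1–C10 leads to a desymmetrising 6-exo radical cyclisation of the iodide A5 onto its prochiral cyclohexadienone, giving the enone A6.
- Cis-fusion is assured by the tether, but the configuration of C5 depends on which enone arm is attacked. That choice rests on a small conformational preference (equatorial oxygen against equatorial methyl in the chair transition state).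
- A5 needs a long linear sequence.
- The C7 side chain would still have to be added to A6.

Key step: step 6

## Route

Step 1
Reactants: 1 (R)-1-(2,4,6-triisopropylphenyl)ethanol; 2 allyl bromide
Product: 3 2-[(1R)-1-(prop-2-en-1-yloxy)ethyl]-1,3,5-triisopropylbenzene
Conditions: NaH, Bu4NI (cat.), THF–DMF, 0 °C to rt
Reagents that add atoms: none
Why: Williamson ether synthesis of a hindered secondary alkoxide with a reactive allylic bromide; the C–O bond of the stereocentre is not touched, so its (R) configuration is retained.

Step 2
Reactants: 3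
Product: 4 2-[(1R)-1-{[(1Z)-prop-1-en-1-yl]oxy}ethyl]-1,3,5-triisopropylbenzene
Conditions: KOtBu, DMSO, rt to 60 °C
Reagents that add atoms: none
Why: Base-mediated isomerisation of an allyl ether to a propenyl ether; the oxygen-coordinated cis allyl anion is protonated at the terminus, which should give the Z enol ether.

Step 3
Reactants: 5 2-methoxy-3-methylphenol; 4
Product: 7 (1R,4S,7R,8R)-3,3-dimethoxy-4,8-dimethyl-7-[(1R)-1-(2,4,6-triisopropylphenyl)ethoxy]bicyclo[2.2.2]oct-5-en-2-one, via masked o-benzoquinone 6 (not isolated)
Conditions: PhI(OAc)2, MeOH, 0 °C to rt (5 added slowly to PhI(OAc)2 and 4); chromatography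
Reagents that add atoms: methanol, CO
Why: Oxidative dearomatisation of 5 by the trivalent iodine reagent in methanol gives the o-quinone monoketal 6, an electron-poor dienone that undergoes an inverse-electron-demand Diels–Alder reaction with the Z enol ether 4. The nucleophilic methyl-bearing carbon bonds to the methyl-bearing diene terminus (C4–C5) and the oxygen-bearing carbon to C2; the endo rule places O and C15 syn to the new C1=C10 bridge and hence cis to C14, and suprafacial addition keeps O and C15 cis. In the s-trans enol ether conformer with the ether C–H in the enol plane the triisopropylphenyl group covers one face, so 6 should add to the other and set C3, C4 and C5 in the absolute sense shown; the minor diastereomer is removed by chromatography.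

Step 4
Reactants: 7
Product: 8 (1R,4S,7R,8R)-4,8-dimethyl-7-[(1R)-1-(2,4,6-triisopropylphenyl)ethoxy]bicyclo[2.2.2]oct-5-en-2-one
Conditions: SmI2 (5 equiv), THF–MeOH, −78 °C to rt
Reagents that add atoms: none
Why: Reductive cleavage of C–O bonds α to a ketone by SmI2 (electron transfer, loss of methoxide, protonation, twice); C6 becomes CH2, so no stereocentre is involved and the isolated alkene and the benzylic ether are inert.

Step 5
Reactants: 8; 9 ethyl vinyl ether
Product: 11 (1R,2R,4S,7R,8R)-2-(1-ethoxyethenyl)-4,8-dimethyl-7-[(1R)-1-(2,4,6-triisopropylphenyl)ethoxy]bicyclo[2.2.2]oct-5-en-2-ol, via (1-ethoxyethenyl)lithium 10 (not isolated)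
Conditions: 9, t-BuLi, THF, −78 to 0 °C; then CeCl3, −78 °C; then 8; H2O work-up
Reagents that add atoms: none
Why: 1,2-addition of an acyl anion equivalent that brings C9 and C8 with the future carbonyl oxygen; CeCl3 suppresses enolisation of the ketone. Attack should come from the face flanked by the C1=C10 bridge, more open than the face flanked by the C3–C4 bridge with its inward C–H bonds, so the alkenyl group ends up syn to C1=C10 as the rearrangement requires.

Step 6
Reactants: 11
Product: 14 (4aS,5R,6S,8aS)-2-ethoxy-4a,5-dimethyl-6-[(1R)-1-(2,4,6-triisopropylphenyl)ethoxy]-1,4,4a,5,6,8a-hexahydronaphthalen-3-yl trifluoromethanesulfonate, via potassium alkoxide 12 (not isolated), via potassium enolate 13 (not isolated)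
Conditions: KH, 18-crown-6, THF, 0 °C to rt; then PhNTf2, −78 °C to rt
Reagents that add atoms: N-phenylbis(trifluoromethanesulfonimide), O=S(=O)(N(c1ccccc1)S(=O)(=O)C(F)(F)F)C(F)(F)F
Why: Deprotonation gives alkoxide 12, whose C9=C8–C7–C2–C1=C10 unit is a 1,5-diene held in a boat by the bicycle; the alkoxide-accelerated [3,3]-sigmatropic shift (anionic oxy-Cope rearrangement) breaks C2–C7 and forms C9–C10 to give enolate 13. The closest known reaction type is the rearrangement of 2-alkenylbicyclo[2.2.2]oct-5-en-2-olates to cis-decalin enolates, including 1-alkoxyalkenyl groups. Ring B (C5–C10) is closed as a six-membered ring by the new C9–C10 σ-bond in a concerted suprafacial process through a boat-like transition state; ring A survives as the C1=C2 cyclohexene. The only new stereocentre, C10, is controlled by the bicycle: C9 can reach C10 only from the side of the C6–C7 bridge, so C9 becomes cis to C6 and H10 cis to the C5 methyl (cis ring fusion). C3, C4 and C5 keep all four bonds and their configuration. The step needs the alkenyl group syn to C1=C10 (secured in step 5) and a rearrangement faster than fragmentation of 12 (secured by the crown-ether-separated potassium alkoxide, release of bicyclic strain and formation of an enolate). It also needs regiodefined trapping: the enolate exists only as C7=C8 and is sulfonylated on oxygen, so C7 carries the leaving group and C8 the masked carbonyl.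

Step 7
Reactants: 15 (R)-4-benzyl-1,3-oxazolidin-2-one; 16 bromoacetyl bromide
Product: 17 (R)-4-benzyl-3-(bromoacetyl)-1,3-oxazolidin-2-one
Conditions: n-BuLi, THF, −78 °C; then 16
Reagents that add atoms: none
Why: N-acylation of the lithiated oxazolidinone; acyl substitution at the acid bromide is much faster than displacement of the α-bromide at −78 °C, and the ring stereocentre is not involved.

Step 8
Reactants: 14; 17
Product: 19 (4R)-4-benzyl-3-{2-[(4aS,5R,6S,8aS)-2-ethoxy-4a,5-dimethyl-6-[(1R)-1-(2,4,6-triisopropylphenyl)ethoxy]-1,4,4a,5,6,8a-hexahydronaphthalen-3-yl]acetyl}-1,3-oxazolidin-2-one, via organozinc bromide 18 (not isolated)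
Conditions: 17, Zn (activated with Me3SiCl), THF, rt; then 14, Pd(PPh3)4 (5 mol %), THF–DMF, 60 °C
Reagents that add atoms: none
Why: Zinc insertion gives the Reformatsky reagent 18, which enters a Negishi-type coupling with the alkenyl triflate (oxidative addition to zerovalent palladium, transmetalation, reductive elimination) to form C7–C11; the enol ether geometry is fixed by the ring and no stereocentre is formed.

Step 9
Reactants: 19
Product: 21 (4R)-4-benzyl-3-{(2R)-2-[(4aS,5R,6S,8aS)-2-ethoxy-4a,5-dimethyl-6-[(1R)-1-(2,4,6-triisopropylphenyl)ethoxy]-1,4,4a,5,6,8a-hexahydronaphthalen-3-yl]propanoyl}-1,3-oxazolidin-2-one, via sodium enolate 20 (not isolated)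
Conditions: NaN(SiMe3)2, THF, −78 °C; then MeI, −78 to −40 °C
Reagents that add atoms: iodomethane, CI
Why: Auxiliary-controlled enolate alkylation: the sodium-chelated Z enolate 20 is methylated on the face away from the benzyl group, which for the (R)-oxazolidinone gives (R) at C11; alkylation occurs at the α-carbon C11 and not through the enol ether.

Step 10
Reactants: 21
Product: 22 methyl (2R)-2-[(4aS,5R,6S,8aS)-2-ethoxy-4a,5-dimethyl-6-[(1R)-1-(2,4,6-triisopropylphenyl)ethoxy]-1,4,4a,5,6,8a-hexahydronaphthalen-3-yl]propanoate
Conditions: MeMgBr, MeOH, CH2Cl2, 0 °C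
Reagents that add atoms: methanol, CO
Why: Transesterification of the N-acyl oxazolidinone by methoxymagnesium bromide at the exocyclic carbonyl; the weakly basic magnesium alkoxide at 0 °C should leave C11 unchanged, and the auxiliary is recovered.

Step 11
Reactants: 22
Product: 23 methyl (2R)-2-[(4aS,5R,6S,8aR)-2-ethoxy-4a,5-dimethyl-6-[(1R)-1-(2,4,6-triisopropylphenyl)ethoxy]-1,4,4a,5,6,7,8,8a-octahydronaphthalen-3-yl]propanoate
Conditions: H2 (1 atm), RhCl(PPh3)3 (10 mol %), benzene, rt
Reagents that add atoms: none
Why: Homogeneous hydrogenation with RhCl(PPh3)3 reduces the cis-disubstituted C1=C2 bond and leaves the tetrasubstituted C7=C8 enol ether and the benzylic ether; no stereocentre is formed (the descriptor at C10 changes only through the priority rules).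

Step 12
Reactants: 23
Product: 24 methyl (2R)-2-[(4aR,5R,6S,8aR)-4a,5-dimethyl-2-oxo-6-[(1R)-1-(2,4,6-triisopropylphenyl)ethoxy]-1,2,4a,5,6,7,8,8a-octahydronaphthalen-3-yl]propanoate
Conditions: DDQ, 2,6-lutidine, CH2Cl2–H2O (20:1), 0 °C to rt
Reagents that add atoms: water, O
Why: Dehydrogenation of an enol ether with DDQ: hydride abstraction from C6 gives the only allylic cation that is stabilised by the ethoxy group without bearing the ester (as at C11) or placing oxygen on the central carbon (as from C9). Hydrolysis of the resulting O-ethyl oxocarbenium ion gives the C6=C7–C8=O enone, so the position of the double bond is dictated by the enol ether made in step 6; C11 is not part of the cation and keeps its configuration.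

Step 13
Reactants: 24
Product: 25 methyl (2R)-2-[(4aR,5R,6S,8aR)-6-hydroxy-4a,5-dimethyl-2-oxo-1,2,4a,5,6,7,8,8a-octahydronaphthalen-3-yl]propanoate
Conditions: CF3CO2H, CH2Cl2, 0 °C
Reagents that add atoms: none
Why: Acid cleavage of the electron-rich secondary benzylic ether by ionisation (the benzylic cation loses a proton to give the styrene); the C3–O bond is not broken, so C3 keeps its configuration, and brief exposure at 0 °C should not move the C6=C7 double bond.

Step 14
Reactants: 25; 26 angelic acid
Product: 28 methyl (2R)-2-[(4aR,5R,6S,8aR)-4a,5-dimethyl-6-{[(2Z)-2-methylbut-2-enoyl]oxy}-2-oxo-1,2,4a,5,6,7,8,8a-octahydronaphthalen-3-yl]propanoate, via mixed anhydride 27 (not isolated)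
Conditions: 26, 2,4,6-trichlorobenzoyl chloride, Et3N, toluene, rt; then 25, toluene, 80 °C
Reagents that add atoms: none
Why: Yamaguchi esterification: the mixed anhydride 27 acylates the hindered secondary alcohol at the angeloyl carbonyl; the protocol avoids strong bases and nucleophilic catalysts that isomerise the Z double bond or epimerise C11, and the C3–O bond is retained.

## Compound list

1 | (R)-1-(2,4,6-triisopropylphenyl)ethanol | C[C@H](c1c(C(C)C)cc(C(C)C)cc1C(C)C)O | starting material
2 | allyl bromide | C=CCBr | starting material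
3 | 2-[(1R)-1-(prop-2-en-1-yloxy)ethyl]-1,3,5-triisopropylbenzene | C[C@H](c1c(C(C)C)cc(C(C)C)cc1C(C)C)OCC=C | intermediate
4 | 2-[(1R)-1-{[(1Z)-prop-1-en-1-yl]oxy}ethyl]-1,3,5-triisopropylbenzene | C[C@H](c1c(C(C)C)cc(C(C)C)cc1C(C)C)O/C=C\C | intermediate
5 | 2-methoxy-3-methylphenol | COc1c(C)cccc1O | starting material
6 | 6,6-dimethoxy-5-methylcyclohexa-2,4-dien-1-one (masked o-benzoquinone) | COC1(OC)C(C)=CC=CC1=O | intermediate
7 | (1R,4S,7R,8R)-3,3-dimethoxy-4,8-dimethyl-7-[(1R)-1-(2,4,6-triisopropylphenyl)ethoxy]bicyclo[2.2.2]oct-5-en-2-one (7-alkoxy and 8-methyl cis, both syn to C5=C6) | C[C@H](c3c(C(C)C)cc(C(C)C)cc3C(C)C)O[C@H]1[C@H]2C=C[C@](C)(C(OC)(OC)C2=O)[C@H]1C | intermediate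
8 | (1R,4S,7R,8R)-4,8-dimethyl-7-[(1R)-1-(2,4,6-triisopropylphenyl)ethoxy]bicyclo[2.2.2]oct-5-en-2-one | C[C@H](c3c(C(C)C)cc(C(C)C)cc3C(C)C)O[C@H]1[C@H]2C=C[C@](C)(CC2=O)[C@H]1C | intermediate
9 | ethyl vinyl ether | C=COCC | starting material
10 | (1-ethoxyethenyl)lithium | [Li]C(=C)OCC | intermediate
11 | (1R,2R,4S,7R,8R)-2-(1-ethoxyethenyl)-4,8-dimethyl-7-[(1R)-1-(2,4,6-triisopropylphenyl)ethoxy]bicyclo[2.2.2]oct-5-en-2-ol (alkenyl group syn to C5=C6) | C[C@H](c3c(C(C)C)cc(C(C)C)cc3C(C)C)O[C@H]1[C@H]2C=C[C@](C)(C[C@]2(O)C(=C)OCC)[C@H]1C | intermediate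
12 | potassium (1R,2R,4S,7R,8R)-2-(1-ethoxyethenyl)-4,8-dimethyl-7-[(1R)-1-(2,4,6-triisopropylphenyl)ethoxy]bicyclo[2.2.2]oct-5-en-2-olate | C[C@H](c3c(C(C)C)cc(C(C)C)cc3C(C)C)O[C@H]1[C@H]2C=C[C@](C)(C[C@]2([O-])C(=C)OCC)[C@H]1C.[K+] | intermediate
13 | potassium (4aS,5R,6S,8aS)-2-ethoxy-4a,5-dimethyl-6-[(1R)-1-(2,4,6-triisopropylphenyl)ethoxy]-1,4,4a,5,6,8a-hexahydronaphthalen-3-olate | C[C@H](c3c(C(C)C)cc(C(C)C)cc3C(C)C)O[C@H]1C=C[C@@H]2CC(OCC)=C([O-])C[C@]2(C)[C@H]1C.[K+] | intermediate
14 | (4aS,5R,6S,8aS)-2-ethoxy-4a,5-dimethyl-6-[(1R)-1-(2,4,6-triisopropylphenyl)ethoxy]-1,4,4a,5,6,8a-hexahydronaphthalen-3-yl trifluoromethanesulfonate | C[C@H](c3c(C(C)C)cc(C(C)C)cc3C(C)C)O[C@H]1C=C[C@@H]2CC(OCC)=C(OS(=O)(=O)C(F)(F)F)C[C@]2(C)[C@H]1C | intermediate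
15 | (R)-4-benzyl-1,3-oxazolidin-2-one | O=C1N[C@H](Cc2ccccc2)CO1 | starting material
16 | bromoacetyl bromide | BrCC(Br)=O | starting material
17 | (R)-4-benzyl-3-(bromoacetyl)-1,3-oxazolidin-2-one | BrCC(=O)N1[C@H](Cc2ccccc2)COC1=O | intermediate
18 | bromo{2-[(4R)-4-benzyl-2-oxo-1,3-oxazolidin-3-yl]-2-oxoethyl}zinc | Br[Zn]CC(=O)N1[C@H](Cc2ccccc2)COC1=O | intermediate
19 | (4R)-4-benzyl-3-{2-[(4aS,5R,6S,8aS)-2-ethoxy-4a,5-dimethyl-6-[(1R)-1-(2,4,6-triisopropylphenyl)ethoxy]-1,4,4a,5,6,8a-hexahydronaphthalen-3-yl]acetyl}-1,3-oxazolidin-2-one | C[C@H](c3c(C(C)C)cc(C(C)C)cc3C(C)C)O[C@H]1C=C[C@@H]2CC(OCC)=C(CC(=O)N4[C@H](Cc5ccccc5)COC4=O)C[C@]2(C)[C@H]1C | intermediate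
20 | sodium (Z)-enolate of 19 | C[C@H](c3c(C(C)C)cc(C(C)C)cc3C(C)C)O[C@H]1C=C[C@@H]2CC(OCC)=C(/C=C(\[O-])N4[C@H](Cc5ccccc5)COC4=O)C[C@]2(C)[C@H]1C.[Na+] | intermediate
21 | (4R)-4-benzyl-3-{(2R)-2-[(4aS,5R,6S,8aS)-2-ethoxy-4a,5-dimethyl-6-[(1R)-1-(2,4,6-triisopropylphenyl)ethoxy]-1,4,4a,5,6,8a-hexahydronaphthalen-3-yl]propanoyl}-1,3-oxazolidin-2-one | C[C@H](c3c(C(C)C)cc(C(C)C)cc3C(C)C)O[C@H]1C=C[C@@H]2CC(OCC)=C([C@@H](C)C(=O)N4[C@H](Cc5ccccc5)COC4=O)C[C@]2(C)[C@H]1C | intermediate
22 | methyl (2R)-2-[(4aS,5R,6S,8aS)-2-ethoxy-4a,5-dimethyl-6-[(1R)-1-(2,4,6-triisopropylphenyl)ethoxy]-1,4,4a,5,6,8a-hexahydronaphthalen-3-yl]propanoate | C[C@H](c3c(C(C)C)cc(C(C)C)cc3C(C)C)O[C@H]1C=C[C@@H]2CC(OCC)=C([C@@H](C)C(=O)OC)C[C@]2(C)[C@H]1C | intermediate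
23 | methyl (2R)-2-[(4aS,5R,6S,8aR)-2-ethoxy-4a,5-dimethyl-6-[(1R)-1-(2,4,6-triisopropylphenyl)ethoxy]-1,4,4a,5,6,7,8,8a-octahydronaphthalen-3-yl]propanoate | C[C@H](c3c(C(C)C)cc(C(C)C)cc3C(C)C)O[C@H]1CC[C@@H]2CC(OCC)=C([C@@H](C)C(=O)OC)C[C@]2(C)[C@H]1C | intermediate
24 | methyl (2R)-2-[(4aR,5R,6S,8aR)-4a,5-dimethyl-2-oxo-6-[(1R)-1-(2,4,6-triisopropylphenyl)ethoxy]-1,2,4a,5,6,7,8,8a-octahydronaphthalen-3-yl]propanoate | C[C@H](c3c(C(C)C)cc(C(C)C)cc3C(C)C)O[C@H]1CC[C@@H]2CC(=O)C([C@@H](C)C(=O)OC)=C[C@]2(C)[C@H]1C | intermediate
25 | methyl (2R)-2-[(4aR,5R,6S,8aR)-6-hydroxy-4a,5-dimethyl-2-oxo-1,2,4a,5,6,7,8,8a-octahydronaphthalen-3-yl]propanoate | O[C@H]1CC[C@@H]2CC(=O)C([C@@H](C)C(=O)OC)=C[C@]2(C)[C@H]1C | intermediate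
26 | angelic acid, (2Z)-2-methylbut-2-enoic acid | C/C=C(/C)C(=O)O | starting material
27 | (2Z)-2-methylbut-2-enoic 2,4,6-trichlorobenzoic anhydride | C/C=C(/C)C(=O)OC(=O)c1c(Cl)cc(Cl)cc1Cl | intermediate
28 | methyl (2R)-2-[(4aR,5R,6S,8aR)-4a,5-dimethyl-6-{[(2Z)-2-methylbut-2-enoyl]oxy}-2-oxo-1,2,4a,5,6,7,8,8a-octahydronaphthalen-3-yl]propanoate (CNP0323033.1) | C/C=C(/C)C(=O)O[C@H]1CC[C@@H]2CC(=O)C([C@@H](C)C(=O)OC)=C[C@]2(C)[C@H]1C | target

## Step count and least certain steps

Total step count: 14. Longest linear sequence: 13 (steps 1–6 and 8–14; step 7 is a one-step branch).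

Step 6 (key step). Fragmentation of alkoxide 12 (loss of the alkenyl anion, or opening towards the C3 ether) may compete with the [3,3] shift, and the electron-rich enolate 13 may be protonated or decompose before it is sulfonylated. Fallback: a neutral variant that avoids the alkoxide. It sets out from 11, which is silylated (Me3SiCl, imidazole) to the trimethylsilyl ether F1. Thermolysis in a sealed tube (toluene, about 200 °C) should give the trimethylsilyl enol ether F2 by the uncatalysed [3,3] shift. Cleavage of F2 with MeLi and trapping with PhNTf2 comes back to the route at 14.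

Step 3. Dimerisation of 6 may outrun the cycloaddition, because the new C4–C5 bond joins two substituted carbons. For the same reason regioselectivity and the facial control by the ether stereocentre may erode. Fallback: a bromine-blocked diene. It sets out from 5, which is brominated para to the hydroxyl group (NBS) to 4-bromo-2-methoxy-3-methylphenol F3. Its monoketal dimerises much more slowly and is combined with 4 under the conditions of step 3 to give the bromo adduct F4. Radical debromination (Bu3SnH, AIBN) comes back at 7.

Step 8. Oxidative addition and transmetalation may be slow at the tetrasubstituted, alkoxy-substituted alkenyl triflate, so that protonation or self-condensation of the zinc enolate 18 takes over. Fallback: reversal of the roles of the partners. It sets out from 14, which is borylated (bis(pinacolato)diboron, PdCl2(dppf), KOAc) to the alkenyl pinacol boronate F5. Palladium-catalysed coupling of F5 with the α-bromo imide 17 (Pd(PPh3)4, K3PO4) comes back at 19.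

Step 12. Hydride abstraction may occur at other activated C–H bonds (C11–H, the benzylic C–H of the auxiliary), the enol ether may hydrolyse to the saturated ketone before it is oxidised, or the enone may be dehydrogenated further. Fallback: selenoxide elimination. It sets out from 23, which is treated with PhSeCl and then aqueous NaHCO3 to give the α-phenylselanyl ketone F6 with selenium on C7. Oxidation with H2O2 and syn-elimination of the selenoxide towards C6 comes back at 24.

Step 14. Acylation of the hindered C3 alcohol may be slow, and prolonged heating with amine may isomerise the angelate to the tiglate or epimerise C11. Fallback: building the Z double bond on the ester. It sets out from 25, which is acylated with 2-[bis(2,2,2-trifluoroethoxy)phosphoryl]propanoic acid (DCC, DMAP cat.) to the phosphonate ester F7. A Still–Gennari olefination of F7 with acetaldehyde (KN(SiMe3)2, 18-crown-6, THF, −78 °C) should give the Z-configured ester and comes back at 28.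

## Further compounds

F1 | step 6 | trimethylsilyl ether of 11 (configuration as in 11) | C[C@H](c3c(C(C)C)cc(C(C)C)cc3C(C)C)O[C@H]1[C@H]2C=C[C@](C)(C[C@]2(O[Si](C)(C)C)C(=C)OCC)[C@H]1C
F2 | step 6 | trimethylsilyl enol ether corresponding to enolate 13 (configuration as in 14) | C[C@H](c3c(C(C)C)cc(C(C)C)cc3C(C)C)O[C@H]1C=C[C@@H]2CC(OCC)=C(O[Si](C)(C)C)C[C@]2(C)[C@H]1C
F3 | step 3 | 4-bromo-2-methoxy-3-methylphenol | COc1c(C)c(Br)ccc1O
F4 | step 3 | 5-bromo derivative of 7 (bromine on the alkene carbon next to the methyl-bearing bridgehead; configuration as in 7) | C[C@H](c3c(C(C)C)cc(C(C)C)cc3C(C)C)O[C@H]1[C@H]2C=C(Br)[C@](C)(C(OC)(OC)C2=O)[C@H]1C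
F5 | step 8 | pinacol alkenylboronate derived from 14 (boron on C7; configuration as in 14) | C[C@H](c3c(C(C)C)cc(C(C)C)cc3C(C)C)O[C@H]1C=C[C@@H]2CC(OCC)=C(B4OC(C)(C)C(C)(C)O4)C[C@]2(C)[C@H]1C
F6 | step 12 | α-phenylselanyl ketone derived from 23 (C8 ketone, selenium on C7, mixture at C7) | C[C@H](c3c(C(C)C)cc(C(C)C)cc3C(C)C)O[C@H]1CC[C@@H]2CC(=O)C([Se]c4ccccc4)([C@@H](C)C(=O)OC)C[C@]2(C)[C@H]1C
F7 | step 14 | 2-[bis(2,2,2-trifluoroethoxy)phosphoryl]propanoate ester of 25 (mixture at the phosphonate α-carbon) | CC(C(=O)O[C@H]1CC[C@@H]2CC(=O)C([C@@H](C)C(=O)OC)=C[C@]2(C)[C@H]1C)P(=O)(OCC(F)(F)F)OCC(F)(F)F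
A1 | alternative 1 | (3R,4S)-4-[(tert-butyldimethylsilyl)oxy]-2,3-dimethylcyclohexan-1-one | CC(C)(C)[Si](C)(C)O[C@H]1CCC(=O)C(C)[C@H]1C
A2 | alternative 1 | (4aR,5R,6S)-6-[(tert-butyldimethylsilyl)oxy]-4a,5-dimethyl-4,4a,5,6,7,8-hexahydronaphthalen-2(3H)-one | CC(C)(C)[Si](C)(C)O[C@H]1CCC2=CC(=O)CC[C@]2(C)[C@H]1C
A3 | alternative 2 | 2-ethynyl-1-methoxy-5,6-dimethylbicyclo[2.2.2]oct-5-en-2-ol (ethynyl syn to C5=C6; one enantiomer drawn) | C#C[C@]1(O)C[C@H]2CC[C@]1(OC)C(C)=C2C
A4 | alternative 2 | (4aR,8aR)-6-methoxy-4a,5-dimethyl-4a,7,8,8a-tetrahydronaphthalen-2(1H)-one | COC1=C(C)[C@@]2(C)C=CC(=O)C[C@H]2CC1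
A5 | alternative 3 | 4-[(2R,3S)-3-[(tert-butyldimethylsilyl)oxy]-5-iodopentan-2-yl]-4-methylcyclohexa-2,5-dien-1-one | CC(C)(C)[Si](C)(C)O[C@@H](CCI)[C@H](C)C1(C)C=CC(=O)C=C1
A6 | alternative 3 | (4aR,5R,6S,8aR)-6-[(tert-butyldimethylsilyl)oxy]-4a,5-dimethyl-4a,5,6,7,8,8a-hexahydronaphthalen-2(1H)-one | CC(C)(C)[Si](C)(C)O[C@H]1CC[C@@H]2CC(=O)C=C[C@]2(C)[C@H]1C
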